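**Retrosynthetic overview**

1. Numbering: 1,2-dihydronaphthalene, C1 (aryl = ring C), C2 (C9H2OH), C3 (C10H2OH), C3=C4, ring A = benzo ring C4a–C8a (OMe on C6, C7, C8), ring B = C1–C4/C4a/C8a. The strategy rests on C1 being doubly benzylic with ring C oxygenated para to it, so C1 can become the electrophilic carbon of a para-quinone methide, while C2 is α to the aldehyde-level carbon C9.
2. Ring B is closed last by the C1–C2 bond: the dienamine of a β,γ-unsaturated aldehyde adds to the quinone methide made in situ from a para-hydroxybenzhydrol; this sets C1 and C2.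
3. The open precursor is cut at C1–C8a (aryllithium of ring A plus O-silyl vanillin). Its C3=C4 alkene with ring A cis to C2 comes from hydroxyl-directed anti-carbomagnesiation of an arylpropargyl alcohol with vinylmagnesium bromide; hydroboration and oxidation turn the vinyl group into C2–C9.
4. After ring closure: reduction at C9, O-methylation of the phenol, desilylation at C10.

Key step: step 10

Assumption: the benzhydrol carbon is carried as both epimers (12 to 16 are racemic), which is harmless because it becomes trigonal in the quinone methide; the sense of induction at C2 is taken from the usual shielding model of (S)-diarylprolinol silyl ethers, and the (R)-catalyst would be used if the opposite sense were found.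

**Route**

Step 1
Reactants: 1 2-bromo-3,4,5-trimethoxybenzaldehyde
Product: 2 2-bromo-1-ethynyl-3,4,5-trimethoxybenzene
Conditions: dimethyl (1-diazo-2-oxopropyl)phosphonate (1.3 equiv), K2CO3 (2 equiv), MeOH, 0 °C → rt
Reagents that add atoms: dimethyl (1-diazo-2-oxopropyl)phosphonate, COP(=O)(OC)C(=[N+]=[N-])C(C)=O
Why: Seyferth–Gilbert homologation in its Ohira–Bestmann form turns an aryl aldehyde into the terminal alkyne under mild carbonate conditions that leave the aryl bromide and methyl ethers untouched.

Step 2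
Reactants: 2 2-bromo-1-ethynyl-3,4,5-trimethoxybenzene
Product: 4 3-(2-bromo-3,4,5-trimethoxyphenyl)prop-2-yn-1-ol, via alkynylmagnesium bromide 3 (not isolated)
Conditions: EtMgBr (1.2 equiv), THF, 0 → 45 °C; (CH2O)n (3 equiv), 45 °C; pH 7 buffer
Reagents that add atoms: formaldehyde (used as paraformaldehyde), C=O
Why: deprotonation of the terminal alkyne by ethylmagnesium bromide (no halogen–metal exchange at the aryl bromide) and addition of the acetylide to formaldehyde is the standard hydroxymethylation to an arylpropargyl alcohol.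

Step 3
Reactants: 4 3-(2-bromo-3,4,5-trimethoxyphenyl)prop-2-yn-1-ol; 5 vinylmagnesium bromide
Product: 7 (2E)-2-[(2-bromo-3,4,5-trimethoxyphenyl)methylidene]but-3-en-1-ol, via oxamagnesacycle 6 (not isolated)
Conditions: 5 (4 equiv, 1 M in THF), toluene, 90 °C; then pH 7 buffer, 0 °C
Reagents that add atoms: none
Why: hydroxyl-directed anti-carbomagnesiation of a propargylic alcohol delivers the vinyl group to the alkyne carbon next to the carbinol carbon and holds magnesium on the aryl-bearing carbon in a five-membered alkoxide chelate, so protonation puts H cis to CH2OH and ring A cis to the vinyl group (E alkene, the geometry needed for ring closure).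

Step 4
Reactants: 7 (2E)-2-[(2-bromo-3,4,5-trimethoxyphenyl)methylidene]but-3-en-1-ol
Product: 8 tert-butyl{[(2E)-2-[(2-bromo-3,4,5-trimethoxyphenyl)methylidene]but-3-en-1-yl]oxy}dimethylsilane
Conditions: TBSCl (1.2 equiv), imidazole (2 equiv), CH2Cl2, 0 °C → rt
Reagents that add atoms: tert-butyldimethylsilyl chloride, CC(C)(C)[Si](C)(C)Cl
Why: routine silylation of a primary allylic alcohol; the silyl ether masks C10–OH through the organolithium, borane and oxidation steps.

Step 5
Reactants: 9 vanillin (4-hydroxy-3-methoxybenzaldehyde)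
Product: 10 4-[(tert-butyldimethylsilyl)oxy]-3-methoxybenzaldehyde
Conditions: TBSCl (1.1 equiv), imidazole (2 equiv), CH2Cl2, rt
Reagents that add atoms: tert-butyldimethylsilyl chloride, CC(C)(C)[Si](C)(C)Cl
Why: routine phenol silylation, needed so that the aldehyde can meet an aryllithium.

Step 6
Reactants: 8 tert-butyl{[(2E)-2-[(2-bromo-3,4,5-trimethoxyphenyl)methylidene]but-3-en-1-yl]oxy}dimethylsilane; 10 4-[(tert-butyldimethylsilyl)oxy]-3-methoxybenzaldehyde
Product: 12 [4-(tert-butyldimethylsilyloxy)-3-methoxyphenyl]{6-[(1E)-2-(tert-butyldimethylsilyloxymethyl)buta-1,3-dien-1-yl]-2,3,4-trimethoxyphenyl}methanol (both carbinol epimers), via aryllithium 11 (not isolated)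
Conditions: n-BuLi (1.05 equiv), THF, −78 °C, 15 min; then 10 (1.1 equiv), −78 → −40 °C; pH 7 buffer
Reagents that add atoms: none
Why: bromine–lithium exchange of the electron-rich aryl bromide is fast at −78 °C (faster than addition to the diene) and the aryllithium adds to the aromatic aldehyde to form the C1–C8a bond; the carbinol centre forms without control, which does not matter because it is erased in step 10.

Step 7
Reactants: 12 benzhydrol diene (as named in step 6)
Product: 14 (3E)-4-{2-[(4-(tert-butyldimethylsilyloxy)-3-methoxyphenyl)(hydroxy)methyl]-3,4,5-trimethoxyphenyl}-3-[(tert-butyldimethylsilyloxy)methyl]but-3-en-1-ol, via alkylborane 13 (not isolated)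
Conditions: 9-BBN (2.5 equiv, 0.5 M in THF), 0 °C → rt; then aq NaOAc, 30% H2O2, 0 °C → rt
Reagents that add atoms: hydrogen peroxide, OO
Why: hydroboration–oxidation with 9-BBN is anti-Markovnikov and should touch only the monosubstituted vinyl group (the trisubstituted, aryl-conjugated C3=C4 is too hindered), one extra equivalent being consumed by the free carbinol; acetate-buffered peroxide should spare the aryl silyl ether.

Step 8
Reactants: 14 primary alcohol (as named in step 7)
Product: 15 (3E)-4-{2-[(4-(tert-butyldimethylsilyloxy)-3-methoxyphenyl)(hydroxy)methyl]-3,4,5-trimethoxyphenyl}-3-[(tert-butyldimethylsilyloxy)methyl]but-3-enal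
Conditions: TEMPO (10 mol%), PhI(OAc)2 (1.2 equiv), CH2Cl2, 0 °C → rt; aq Na2S2O3
Reagents that add atoms: none
Why: the oxoammonium (TEMPO/PhI(OAc)2) oxidation strongly prefers unhindered primary alcohols, so C9 should be oxidised while the secondary benzhydrol, flanked on ring A by two ortho substituents, stays; the near-neutral medium should not move C3=C4 into conjugation.

Step 9
Reactants: 15 aldehyde (as named in step 8)
Product: 16 (3E)-3-[(tert-butyldimethylsilyloxy)methyl]-4-{2-[hydroxy(4-hydroxy-3-methoxyphenyl)methyl]-3,4,5-trimethoxyphenyl}but-3-enal (both carbinol epimers)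
Conditions: Bu4NF (1.05 equiv), AcOH (1.1 equiv), THF, −20 °C, 20 min; pH 7 buffer; used at once without chromatography
Reagents that add atoms: none
Why: fluoride cleaves the aryl O–Si bond (phenoxide leaving group) much faster than the primary alkyl O–Si bond, and acetic acid buffering at low temperature should protect the β,γ-unsaturated aldehyde from base-induced isomerisation.

Step 10
Reactants: 16 para-hydroxybenzhydrol aldehyde (as named in step 9)
Product: 19 (1R,2S)-3-[(tert-butyldimethylsilyloxy)methyl]-1-(4-hydroxy-3-methoxyphenyl)-6,7,8-trimethoxy-1,2-dihydronaphthalene-2-carbaldehyde, via para-quinone methide aldehyde 17 (not isolated), via quinone methide dienamine 18 (not isolated)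
Conditions: (S)-2-[diphenyl(trimethylsilyloxy)methyl]pyrrolidine (20 mol%), (PhO)2P(O)OH (20 mol%), CHCl3 (0.05 M), −20 → 0 °C; crude product taken straight into step 11
Reagents that add atoms: none
Why: Proposed new method: diphenyl phosphate should ionise the para-hydroxybenzhydrol of 16 to the neutral para-quinone methide 17 while the secondary amine condenses with the β,γ-unsaturated aldehyde to the linear dienamine 18, whose α-carbon C2 adds to the methide carbon C1 (1,6-addition, driven by rearomatisation of ring C), after which the water set free hydrolyses the iminium ion and returns the catalyst. The closest known reactions are the aminocatalytic intramolecular 1,6-addition of saturated aldehyde enamines to para-quinone methides and the acid-promoted formation of such methides from para-hydroxybenzyl alcohols; what is untested is a dienamine as the α-nucleophile. Ring B closes in a 6-(enolexo)-exo-trig mode, made easy by the E alkene that holds ring A cis to C2, and attack through the γ-carbon C4 is ruled out because it would give a four-membered ring. C2 is controlled by the catalyst, whose diphenyl(silyloxy)methyl group shields the Re face of the dienamine α-carbon so that C1 bonds to the Si face (2S), and C1 is controlled by the half-chair transition state, in which the C1 aryl group avoids the peri C8 methoxy group and C9 avoids the C10 arm, which places them trans (1R). The step needs the dienamine pathway to outrun the racemic acid-only enol cyclisation and the cationic closure of C1 onto C3=C4, which the weak acid, the low temperature and the only moderately electrophilic neutral methide should secure, and it needs ring A to stay cis to C2, which holds because any E/Z exchange through the conjugated iminium ion is reversible and only the E isomer can close.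

Step 11
Reactants: 19 dihydronaphthalene aldehyde (as named in step 10)
Product: 20 [(1R,2S)-3-[(tert-butyldimethylsilyloxy)methyl]-1-(4-hydroxy-3-methoxyphenyl)-6,7,8-trimethoxy-1,2-dihydronaphthalen-2-yl]methanol
Conditions: NaBH4 (1.5 equiv), MeOH/CH2Cl2, −20 → 0 °C
Reagents that add atoms: none
Why: borohydride reduces the aldehyde without touching the styrenyl alkene, and immediate reduction removes the epimerisable α-formyl situation at C2, whose configuration is kept.

Step 12
Reactants: 20 phenol alcohol (as named in step 11)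
Product: 21 [(1R,2S)-3-[(tert-butyldimethylsilyloxy)methyl]-1-(3,4-dimethoxyphenyl)-6,7,8-trimethoxy-1,2-dihydronaphthalen-2-yl]methanol
Conditions: MeI (2 equiv), K2CO3 (2 equiv), acetone, rt → 40 °C
Reagents that add atoms: iodomethane, CI
Why: Williamson O-methylation; carbonate deprotonates only the phenol, so the primary alcohol is left alone and ring C becomes the 3,4-dimethoxyphenyl group.

Step 13
Reactants: 21 silyl ether (as named in step 12)
Product: 22 [(1R,2S)-1-(3,4-dimethoxyphenyl)-6,7,8-trimethoxy-1,2-dihydronaphthalene-2,3-diyl]dimethanol (target)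
Conditions: Bu4NF (1.5 equiv), THF, 0 °C → rt
Reagents that add atoms: none
Why: fluoride desilylation frees the C10 alcohol and does not touch either stereocentre.

**Compound list**

1 | 2-bromo-3,4,5-trimethoxybenzaldehyde | COc1cc(C=O)c(Br)c(OC)c1OC | starting material
2 | 2-bromo-1-ethynyl-3,4,5-trimethoxybenzene | COc1cc(C#C)c(Br)c(OC)c1OC | intermediate
3 | [(2-bromo-3,4,5-trimethoxyphenyl)ethynyl]magnesium bromide | COc1cc(C#C[Mg]Br)c(Br)c(OC)c1OC | intermediate (not isolated)
4 | 3-(2-bromo-3,4,5-trimethoxyphenyl)prop-2-yn-1-ol | COc1cc(C#CCO)c(Br)c(OC)c1OC | intermediate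
5 | vinylmagnesium bromide | C=C[Mg]Br | starting material
6 | 3-(2-bromo-3,4,5-trimethoxyphenyl)-4-ethenyl-2,5-dihydro-1,2-oxamagnesole (chelated alkenylmagnesium alkoxide) | COc1cc(C2=C(C=C)CO[Mg]2)c(Br)c(OC)c1OC | intermediate (not isolated)
7 | (2E)-2-[(2-bromo-3,4,5-trimethoxyphenyl)methylidene]but-3-en-1-ol | COc1cc(/C=C(\C=C)CO)c(Br)c(OC)c1OC | intermediate
8 | tert-butyl{[(2E)-2-[(2-bromo-3,4,5-trimethoxyphenyl)methylidene]but-3-en-1-yl]oxy}dimethylsilane | COc1cc(/C=C(\C=C)CO[Si](C)(C)C(C)(C)C)c(Br)c(OC)c1OC | intermediate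
9 | vanillin | COc1cc(C=O)ccc1O | starting material
10 | 4-[(tert-butyldimethylsilyl)oxy]-3-methoxybenzaldehyde | COc1cc(C=O)ccc1O[Si](C)(C)C(C)(C)C | intermediate
11 | {6-[(1E)-2-(tert-butyldimethylsilyloxymethyl)buta-1,3-dien-1-yl]-2,3,4-trimethoxyphenyl}lithium | COc1cc(/C=C(\C=C)CO[Si](C)(C)C(C)(C)C)c([Li])c(OC)c1OC | intermediate (not isolated)
12 | [4-(tert-butyldimethylsilyloxy)-3-methoxyphenyl]{6-[(1E)-2-(tert-butyldimethylsilyloxymethyl)buta-1,3-dien-1-yl]-2,3,4-trimethoxyphenyl}methanol (both carbinol epimers) | COc1cc(/C=C(\C=C)CO[Si](C)(C)C(C)(C)C)c(C(O)c2ccc(O[Si](C)(C)C(C)(C)C)c(OC)c2)c(OC)c1OC | intermediate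
13 | B-alkyl-9-borabicyclo[3.3.1]nonane of 12, with the carbinol oxygen as its 9-BBN borinate | COc1cc(/C=C(\CCB2C3CCCC2CCC3)CO[Si](C)(C)C(C)(C)C)c(C(OB2C3CCCC2CCC3)c2ccc(O[Si](C)(C)C(C)(C)C)c(OC)c2)c(OC)c1OC | intermediate (not isolated)
14 | (3E)-4-{2-[(4-(tert-butyldimethylsilyloxy)-3-methoxyphenyl)(hydroxy)methyl]-3,4,5-trimethoxyphenyl}-3-[(tert-butyldimethylsilyloxy)methyl]but-3-en-1-ol | COc1cc(/C=C(\CCO)CO[Si](C)(C)C(C)(C)C)c(C(O)c2ccc(O[Si](C)(C)C(C)(C)C)c(OC)c2)c(OC)c1OC | intermediate
15 | (3E)-4-{2-[(4-(tert-butyldimethylsilyloxy)-3-methoxyphenyl)(hydroxy)methyl]-3,4,5-trimethoxyphenyl}-3-[(tert-butyldimethylsilyloxy)methyl]but-3-enal | COc1cc(/C=C(\CC=O)CO[Si](C)(C)C(C)(C)C)c(C(O)c2ccc(O[Si](C)(C)C(C)(C)C)c(OC)c2)c(OC)c1OC | intermediate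
16 | (3E)-3-[(tert-butyldimethylsilyloxy)methyl]-4-{2-[hydroxy(4-hydroxy-3-methoxyphenyl)methyl]-3,4,5-trimethoxyphenyl}but-3-enal (key-step precursor) | COc1cc(/C=C(\CC=O)CO[Si](C)(C)C(C)(C)C)c(C(O)c2ccc(O)c(OC)c2)c(OC)c1OC | intermediate
17 | (3E)-3-[(tert-butyldimethylsilyloxy)methyl]-4-{3,4,5-trimethoxy-2-[(3-methoxy-4-oxocyclohexa-2,5-dien-1-ylidene)methyl]phenyl}but-3-enal (para-quinone methide) | COc1cc(/C=C(\CC=O)CO[Si](C)(C)C(C)(C)C)c(C=C2C=CC(=O)C(OC)=C2)c(OC)c1OC | intermediate (not isolated)
18 | (1E,3E)-dienamine of 17 with (S)-2-[diphenyl(trimethylsilyloxy)methyl]pyrrolidine | COc1cc(/C=C(\C=C\N2CCC[C@H]2C(O[Si](C)(C)C)(c2ccccc2)c2ccccc2)CO[Si](C)(C)C(C)(C)C)c(C=C2C=CC(=O)C(OC)=C2)c(OC)c1OC | intermediate (not isolated)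
19 | (1R,2S)-3-[(tert-butyldimethylsilyloxy)methyl]-1-(4-hydroxy-3-methoxyphenyl)-6,7,8-trimethoxy-1,2-dihydronaphthalene-2-carbaldehyde (key-step product) | Oc1ccc([C@@H]2c3c(cc(OC)c(OC)c3OC)C=C(CO[Si](C)(C)C(C)(C)C)[C@H]2C=O)cc1OC | intermediate
20 | [(1R,2S)-3-[(tert-butyldimethylsilyloxy)methyl]-1-(4-hydroxy-3-methoxyphenyl)-6,7,8-trimethoxy-1,2-dihydronaphthalen-2-yl]methanol | Oc1ccc([C@@H]2c3c(cc(OC)c(OC)c3OC)C=C(CO[Si](C)(C)C(C)(C)C)[C@H]2CO)cc1OC | intermediate
21 | [(1R,2S)-3-[(tert-butyldimethylsilyloxy)methyl]-1-(3,4-dimethoxyphenyl)-6,7,8-trimethoxy-1,2-dihydronaphthalen-2-yl]methanol | COc1ccc([C@@H]2c3c(cc(OC)c(OC)c3OC)C=C(CO[Si](C)(C)C(C)(C)C)[C@H]2CO)cc1OC | intermediate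
22 | [(1R,2S)-1-(3,4-dimethoxyphenyl)-6,7,8-trimethoxy-1,2-dihydronaphthalene-2,3-diyl]dimethanol | COc1ccc([C@@H]2c3c(cc(OC)c(OC)c3OC)C=C(CO)[C@H]2CO)cc1OC | target

**Step count and risks**

Total steps: 13. Longest linear sequence: 12 (steps 1–4 and 6–13; step 5 is a one-step branch).

Most likely to fail:

1. Step 10 (the step carrying the new-method label). What may go wrong: the acid-only enol cyclisation may compete and erode enantiopurity, facial control by the catalyst may be poor in the cyclic transition state, the benzhydryl cation/methide may close onto C3=C4 instead (indene formation), or the catalyst may be consumed by N-alkylation at C1. Fallback by known auxiliary chemistry, setting out from 15 and returning at 20: Pinnick oxidation (NaClO2, NaH2PO4, 2-methyl-2-butene, t-BuOH/H2O) would give (3E)-4-{2-[(4-(tert-butyldimethylsilyloxy)-3-methoxyphenyl)(hydroxy)methyl]-3,4,5-trimethoxyphenyl}-3-[(tert-butyldimethylsilyloxy)methyl]but-3-enoic acid F1. Coupling with (S)-4-isopropyl-1,3-thiazolidine-2-thione (EDC·HCl, DMAP, CH2Cl2) would give the N-acyl thiazolidinethione F2. TiCl4 (2.2 equiv) and i-Pr2NEt in CH2Cl2 (−78 → −40 °C) would form the chelated Z titanium enolate and ionise the benzhydrol to the diarylmethyl cation, which needs no free phenol because the para-silyloxy and methoxy groups stabilise it. The enolate should capture it on the face anti to the isopropyl group (stereoselective SN1 alkylation of a chiral titanium enolate) to give the trans-(1R,2S) cyclised N-acyl thiazolidinethione F3. NaBH4 (THF/H2O, 0 °C) would remove the auxiliary reductively to the bis-silylated alcohol F4, and K2CO3/MeOH (rt) would cleave only the aryl silyl ether to give 20.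

2. Step 3. What may go wrong: carbomagnesiation of the ortho-substituted, electron-rich arylalkyne may be slow, so that only the alkoxide forms, or prolonged heating may erode the regio- and anti-selectivity. Fallback, setting out from 4 and returning at 7: ruthenium-catalysed hydroxyl-directed trans-hydrostannation ([Cp*RuCl]4 cat., Bu3SnH, CH2Cl2, rt) would place tin on the carbon next to the carbinol carbon, trans to the new H, giving (2Z)-3-(2-bromo-3,4,5-trimethoxyphenyl)-2-(tributylstannyl)prop-2-en-1-ol F5. Iododestannylation (I2, CH2Cl2, 0 °C) would give (2Z)-3-(2-bromo-3,4,5-trimethoxyphenyl)-2-iodoprop-2-en-1-ol F6 with retention. Stille coupling with tributyl(vinyl)stannane (Pd(PPh3)4, CuI, CsF, DMF, rt), selective for the alkenyl iodide over the hindered aryl bromide, would give 7 with ring A cis to the vinyl group.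

3. Step 9. What may go wrong: fluoride may also remove the alkyl silyl ether, the basic medium may shift C3=C4 into conjugation or start aldol condensation of the aldehyde, or the quinone methide may form early. Fallback with a phenol protecting group that is removed under neutral conditions, setting out from 14 and returning at 16: K2CO3/MeOH (rt) would cleave the aryl silyl ether before any aldehyde is present, giving (3E)-3-[(tert-butyldimethylsilyloxy)methyl]-4-{2-[hydroxy(4-hydroxy-3-methoxyphenyl)methyl]-3,4,5-trimethoxyphenyl}but-3-en-1-ol F7. Allyl chloroformate with K2CO3 in acetone (0 °C) would acylate only the phenoxide to the aryl allyl carbonate F8. TEMPO/PhI(OAc)2 (CH2Cl2) would oxidise the primary alcohol to the aldehyde carbonate F9. Pd(PPh3)4 (3 mol%) with PhSO2Na in THF/H2O (rt) would remove the allyloxycarbonyl group under neutral conditions to give 16.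

**Further compounds**

F1 | step 10 | (3E)-4-{2-[(4-(tert-butyldimethylsilyloxy)-3-methoxyphenyl)(hydroxy)methyl]-3,4,5-trimethoxyphenyl}-3-[(tert-butyldimethylsilyloxy)methyl]but-3-enoic acid | COc1cc(/C=C(\CC(=O)O)CO[Si](C)(C)C(C)(C)C)c(C(O)c2ccc(O[Si](C)(C)C(C)(C)C)c(OC)c2)c(OC)c1OC
F2 | step 10 | N-acyl (S)-4-isopropyl-1,3-thiazolidine-2-thione of F1 | COc1cc(/C=C(\CC(=O)N2[C@@H](C(C)C)CSC2=S)CO[Si](C)(C)C(C)(C)C)c(C(O)c2ccc(O[Si](C)(C)C(C)(C)C)c(OC)c2)c(OC)c1OC
F3 | step 10 | (1R,2S)-1-[4-(tert-butyldimethylsilyloxy)-3-methoxyphenyl]-3-[(tert-butyldimethylsilyloxy)methyl]-6,7,8-trimethoxy-1,2-dihydronaphthalene-2-carbonyl (S)-4-isopropyl-1,3-thiazolidine-2-thione | CC(C)(C)[Si](C)(C)Oc1ccc([C@@H]2c3c(cc(OC)c(OC)c3OC)C=C(CO[Si](C)(C)C(C)(C)C)[C@H]2C(=O)N2[C@@H](C(C)C)CSC2=S)cc1OC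
F4 | step 10 | [(1R,2S)-1-[4-(tert-butyldimethylsilyloxy)-3-methoxyphenyl]-3-[(tert-butyldimethylsilyloxy)methyl]-6,7,8-trimethoxy-1,2-dihydronaphthalen-2-yl]methanol | CC(C)(C)[Si](C)(C)Oc1ccc([C@@H]2c3c(cc(OC)c(OC)c3OC)C=C(CO[Si](C)(C)C(C)(C)C)[C@H]2CO)cc1OC
F5 | step 3 | (2Z)-3-(2-bromo-3,4,5-trimethoxyphenyl)-2-(tributylstannyl)prop-2-en-1-ol | COc1cc(/C=C(\[Sn](CCCC)(CCCC)CCCC)CO)c(Br)c(OC)c1OC
F6 | step 3 | (2Z)-3-(2-bromo-3,4,5-trimethoxyphenyl)-2-iodoprop-2-en-1-ol | COc1cc(/C=C(\I)CO)c(Br)c(OC)c1OC
F7 | step 9 | (3E)-3-[(tert-butyldimethylsilyloxy)methyl]-4-{2-[hydroxy(4-hydroxy-3-methoxyphenyl)methyl]-3,4,5-trimethoxyphenyl}but-3-en-1-ol | COc1cc(/C=C(\CCO)CO[Si](C)(C)C(C)(C)C)c(C(O)c2ccc(O)c(OC)c2)c(OC)c1OC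
F8 | step 9 | allyl aryl carbonate of F7 (allyloxycarbonyl on the phenol oxygen) | COc1cc(/C=C(\CCO)CO[Si](C)(C)C(C)(C)C)c(C(O)c2ccc(OC(=O)OCC=C)c(OC)c2)c(OC)c1OC
F9 | step 9 | (3E)-4-{2-[(4-(allyloxycarbonyloxy)-3-methoxyphenyl)(hydroxy)methyl]-3,4,5-trimethoxyphenyl}-3-[(tert-butyldimethylsilyloxy)methyl]but-3-enal | COc1cc(/C=C(\CC=O)CO[Si](C)(C)C(C)(C)C)c(C(O)c2ccc(OC(=O)OCC=C)c(OC)c2)c(OC)c1OC
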